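**Plan**
- Retrosynthesis cuts, in order: the three O–Si bonds; the bond from the guaiacyl ring carbon C1 to the carbinol carbon C7; the C7 oxidation level (aldehyde back to ester); the C8–O bond to the 2,6-dimethoxyaryl ring.
- Forward: the C7–C8–C9 chain comes from methyl (R)-glycerate acetonide; the B ring is attached at O–C8 by Mitsunobu etherification; the ester is taken to the aldehyde; the A ring is joined at C7; one global desilylation ends the route. No ring is formed.
- Stereochemistry: C8 (S) comes from the chiral pool by SN2 inversion of the (R)-α-hydroxy ester. C7 (S) is set by 1,2-induction from C8 in the aryl addition (Cram chelate, threo).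
- Enabling feature: the C8 ether oxygen sits on C1' of the B ring next to the 2'-OMe oxygen. Together they hold Mg2+, which also binds the C7 carbonyl oxygen in a five-membered chelate ring (Mg–O=C7–C8–O), so the aryl group enters from the C8–H face.
- Helpers: a bulky, non-chelating silyl ether at O9 and silyl ethers on both phenols, all removed together in the last step.

Key step: step 8

Remark: lignan numbering is used (C7 benzylic carbinol carbon, C8 ether-bearing carbon, C9 CH2OH; A ring = guaiacyl ring, B ring = 2,6-dimethoxyaryl ring, primed atoms). The target SMILES is read as (7S,8S), the threo isomer.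

**Step 1**
Reactants: 1 methyl (R)-2,2-dimethyl-1,3-dioxolane-4-carboxylate
Product: 2 methyl (R)-2,3-dihydroxypropanoate
Conditions: Dowex 50W (H+ form, cat.), MeOH, rt; filter, evaporate
Reagents that add atoms: none
Why: acid-catalysed transacetalisation with the solvent (acetonide cleavage) should free the diol without touching the methyl ester or the stereocentre.

**Step 2**
Reactants: 2 methyl (R)-2,3-dihydroxypropanoate
Product: 3 methyl (R)-3-[(tert-butyldiphenylsilyl)oxy]-2-hydroxypropanoate
Conditions: TBDPSCl (1.05 equiv), imidazole, CH2Cl2, 0 °C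
Reagents that add atoms: tert-butyl(chloro)diphenylsilane, CC(C)(C)[Si](Cl)(c1ccccc1)c1ccccc1
Why: selective silylation, in which the bulky silyl chloride should take the primary hydroxyl over the secondary one next to the ester, and which installs the non-chelating group wanted at O9.

**Step 3**
Reactants: 4 2,6-dimethoxy-1,4-benzoquinone
Product: 5 2,6-dimethoxybenzene-1,4-diol
Conditions: Na2S2O4, H2O/EtOAc, rt, under Ar; used at once
Reagents that add atoms: none
Why: dithionite reduction of a quinone to its hydroquinone is a standard two-electron reduction and leaves the methyl ethers untouched.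

**Step 4**
Reactants: 5 2,6-dimethoxybenzene-1,4-diol
Product: 6 2,6-dimethoxy-4-[(triisopropylsilyl)oxy]phenol
Conditions: TIPSCl (1.0 equiv), imidazole, DMF, 0 °C, Ar
Reagents that add atoms: chlorotri(propan-2-yl)silane, CC(C)[Si](Cl)(C(C)C)C(C)C
Why: regioselective phenol silylation, since the 4-OH is unhindered and the more acidic one, whereas the 1-OH is flanked by and hydrogen-bonded to two methoxy groups.

**Step 5**
Reactants: 3 methyl (R)-3-[(tert-butyldiphenylsilyl)oxy]-2-hydroxypropanoate; 6 2,6-dimethoxy-4-[(triisopropylsilyl)oxy]phenol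
Product: 7 methyl (S)-3-[(tert-butyldiphenylsilyl)oxy]-2-{2,6-dimethoxy-4-[(triisopropylsilyl)oxy]phenoxy}propanoate
Conditions: PPh3, DIAD, toluene, 0 °C → rt
Reagents that add atoms: none
Why: Mitsunobu etherification of an α-hydroxy ester, an activated SN2 site, by the phenol should proceed with clean inversion (R → S) and so set C8.

**Step 6**
Reactants: 7 methyl (S)-3-[(tert-butyldiphenylsilyl)oxy]-2-{2,6-dimethoxy-4-[(triisopropylsilyl)oxy]phenoxy}propanoate
Product: 8 (S)-3-[(tert-butyldiphenylsilyl)oxy]-2-{2,6-dimethoxy-4-[(triisopropylsilyl)oxy]phenoxy}propanal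
Conditions: DIBAL-H (1.1 equiv), CH2Cl2, −78 °C; MeOH, aq. Rochelle salt; used crude at once
Reagents that add atoms: none
Why: partial DIBAL reduction of an α-oxygenated ester at −78 °C should stop at the aldehyde oxidation level until work-up, and the neutral cold work-up should leave C8 intact.

**Step 7**
Reactants: 9 4-bromo-2-methoxyphenol
Product: 10 (4-bromo-2-methoxyphenoxy)tri(propan-2-yl)silane
Conditions: TIPSCl, imidazole, DMF, rt
Reagents that add atoms: chlorotri(propan-2-yl)silane, CC(C)[Si](Cl)(C(C)C)C(C)C
Why: phenol silylation gives a protecting group that should tolerate halogen–lithium exchange and the aryl-magnesium stage.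

**Step 8**
Reactants: 8 (S)-3-[(tert-butyldiphenylsilyl)oxy]-2-{2,6-dimethoxy-4-[(triisopropylsilyl)oxy]phenoxy}propanal; 10 (4-bromo-2-methoxyphenoxy)tri(propan-2-yl)silane
Product: 13 (1S,2S)-3-[(tert-butyldiphenylsilyl)oxy]-2-{2,6-dimethoxy-4-[(triisopropylsilyl)oxy]phenoxy}-1-{3-methoxy-4-[(triisopropylsilyl)oxy]phenyl}propan-1-ol, via aryllithium 11 (not isolated), via arylmagnesium bromide 12 (not isolated)
Conditions: 10 (1.6 equiv), t-BuLi (3.2 equiv), Et2O, −78 °C; MgBr2·OEt2 (1.7 equiv), −78 → 0 °C; added to 8 + MgBr2·OEt2 (2 equiv), CH2Cl2, −78 °C; aq. NH4Cl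
Reagents that add atoms: none
Why: The aryl Grignard 12 adds to the C7 aldehyde of 8 while Mg2+ is held in a five-membered chelate between the carbonyl oxygen and the C8 ether oxygen (helped by the neighbouring 2'-OMe oxygen, a veratrole-like bidentate site), so that C7=O and C8–O are syn-coplanar and the nucleophile approaches along the Bürgi–Dunitz path past C8–H and not past the CH2OTBDPS arm. The closest known reaction type is the chelation-controlled (Cram chelate) addition of Grignard reagents to α-alkoxy aldehydes, here with an α-aryloxy donor. No ring of the product is closed; the only ring is the transient magnesium chelate, which is lost on work-up. C7 is the one new stereocentre and should be set as S by 1,2-induction from the existing (S)-C8, which corresponds to the syn (threo) relationship of O7 and O8. The step needs diastereofacial selectivity and configurational integrity at C8: the weakly coordinating Et2O/CH2Cl2 medium, pre-complexation with MgBr2 and the bulky non-chelating silyl ether at O9 (no competing six-membered β-chelate) should secure the first, and −78 °C together with the less basic aryl-magnesium (not aryl-lithium) nucleophile the second. It also needs 1,2-addition to win over enolisation and β-elimination of the silyloxy group, which low temperature and Lewis-acid activation of the carbonyl favour.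

**Step 9**
Reactants: 13 (1S,2S)-3-[(tert-butyldiphenylsilyl)oxy]-2-{2,6-dimethoxy-4-[(triisopropylsilyl)oxy]phenoxy}-1-{3-methoxy-4-[(triisopropylsilyl)oxy]phenyl}propan-1-ol
Product: 14 (1S,2S)-1-(4-hydroxy-3-methoxyphenyl)-2-(4-hydroxy-2,6-dimethoxyphenoxy)propane-1,3-diol
Conditions: TBAF (4 equiv), AcOH (4 equiv), THF, 0 °C → rt, Ar
Reagents that add atoms: none
Why: fluoride-mediated desilylation should cleave the primary TBDPS ether and both aryl TIPS ethers in one operation, and the acetic acid buffer and inert atmosphere should protect the p-hydroxybenzyl alcohol and the electron-rich phenols from base-induced quinone methide formation and oxidation, so that neither stereocentre is touched.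

**Compound list**
1 | methyl (R)-2,2-dimethyl-1,3-dioxolane-4-carboxylate | COC(=O)[C@H]1COC(C)(C)O1 | starting material
2 | methyl (R)-2,3-dihydroxypropanoate | COC(=O)[C@H](O)CO | intermediate
3 | methyl (R)-3-[(tert-butyldiphenylsilyl)oxy]-2-hydroxypropanoate | COC(=O)[C@H](O)CO[Si](c1ccccc1)(c1ccccc1)C(C)(C)C | intermediate
4 | 2,6-dimethoxy-1,4-benzoquinone | COC1=CC(=O)C=C(OC)C1=O | starting material
5 | 2,6-dimethoxybenzene-1,4-diol | COc1cc(O)cc(OC)c1O | intermediate
6 | 2,6-dimethoxy-4-[(triisopropylsilyl)oxy]phenol | COc1cc(O[Si](C(C)C)(C(C)C)C(C)C)cc(OC)c1O | intermediate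
7 | methyl (S)-3-[(tert-butyldiphenylsilyl)oxy]-2-{2,6-dimethoxy-4-[(triisopropylsilyl)oxy]phenoxy}propanoate | COC(=O)[C@@H](Oc1c(OC)cc(O[Si](C(C)C)(C(C)C)C(C)C)cc1OC)CO[Si](c1ccccc1)(c1ccccc1)C(C)(C)C | intermediate
8 | (S)-3-[(tert-butyldiphenylsilyl)oxy]-2-{2,6-dimethoxy-4-[(triisopropylsilyl)oxy]phenoxy}propanal | O=C[C@@H](Oc1c(OC)cc(O[Si](C(C)C)(C(C)C)C(C)C)cc1OC)CO[Si](c1ccccc1)(c1ccccc1)C(C)(C)C | intermediate
9 | 4-bromo-2-methoxyphenol | COc1cc(Br)ccc1O | starting material
10 | (4-bromo-2-methoxyphenoxy)tri(propan-2-yl)silane | COc1cc(Br)ccc1O[Si](C(C)C)(C(C)C)C(C)C | intermediate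
11 | {3-methoxy-4-[(triisopropylsilyl)oxy]phenyl}lithium | [Li]c1ccc(O[Si](C(C)C)(C(C)C)C(C)C)c(OC)c1 | intermediate (not isolated)
12 | {3-methoxy-4-[(triisopropylsilyl)oxy]phenyl}magnesium bromide | Br[Mg]c1ccc(O[Si](C(C)C)(C(C)C)C(C)C)c(OC)c1 | intermediate (not isolated)
13 | (1S,2S)-3-[(tert-butyldiphenylsilyl)oxy]-2-{2,6-dimethoxy-4-[(triisopropylsilyl)oxy]phenoxy}-1-{3-methoxy-4-[(triisopropylsilyl)oxy]phenyl}propan-1-ol | COc1cc([C@H](O)[C@H](CO[Si](c2ccccc2)(c2ccccc2)C(C)(C)C)Oc2c(OC)cc(O[Si](C(C)C)(C(C)C)C(C)C)cc2OC)ccc1O[Si](C(C)C)(C(C)C)C(C)C | intermediate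
14 | (1S,2S)-1-(4-hydroxy-3-methoxyphenyl)-2-(4-hydroxy-2,6-dimethoxyphenoxy)propane-1,3-diol | COc1cc([C@H](O)[C@H](CO)Oc2c(OC)cc(O)cc2OC)ccc1O | target

**Totals**
Total step count: 9.
Longest linear sequence: 6 steps (steps 1, 2, 5, 6, 8, 9; equally steps 3, 4, 5, 6, 8, 9).

**Steps most likely to fail**

Step 8. The aryl ether oxygen may bind magnesium too weakly, so that open-chain polar Felkin–Anh attack competes and the facial selectivity drops or turns toward the erythro series. The basic reagent may also enolise the aldehyde and erode C8. Fallback: the ring-to-C7 bond is made at the ketone oxidation level and C7 is then set by hydride instead of by the aryl group. The fallback sets out from ester 7. With MeNH(OMe)·HCl and i-PrMgCl (THF, −20 °C) it should give the Weinreb amide (S)-3-[(tert-butyldiphenylsilyl)oxy]-2-{2,6-dimethoxy-4-[(triisopropylsilyl)oxy]phenoxy}-N-methoxy-N-methylpropanamide F1. Aryllithium 11 (from 10, t-BuLi, THF, −78 °C) should add once to the amide and give, after work-up, the ketone (S)-3-[(tert-butyldiphenylsilyl)oxy]-2-{2,6-dimethoxy-4-[(triisopropylsilyl)oxy]phenoxy}-1-{3-methoxy-4-[(triisopropylsilyl)oxy]phenyl}propan-1-one F2. Reduction with K-Selectride and 18-crown-6 in THF at −78 °C, conditions that disfavour chelation, should follow the polar Felkin–Anh model (hydride anti to the C8–OAr bond) and lead to the threo alcohol, so the route is rejoined at 13.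

Step 5. The di-ortho-substituted, weakly acidic phenol may attack the oxyphosphonium intermediate too slowly, so that elimination toward the enol ether or alkylation of the reduced azodicarboxylate takes over. Fallback: the redox condensation is replaced by a discrete, far more reactive electrophile and a preformed phenoxide. The fallback sets out from 3. Tf2O and 2,6-lutidine (CH2Cl2, −78 °C) should give methyl (R)-3-[(tert-butyldiphenylsilyl)oxy]-2-{[(trifluoromethyl)sulfonyl]oxy}propanoate F3. Phenol 6 with K2CO3 in MeCN at 0 °C should then displace the triflate with inversion, so the route is rejoined at 7.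

Step 6. The reduction may run past the aldehyde to the primary alcohol, and the α-aryloxy aldehyde may epimerise at C8 during work-up and handling. Fallback: the aldehyde is reached by full reduction and re-oxidation. The fallback sets out from 7. LiBH4 in THF at 0 °C (quenched cold with NH4Cl to avoid 1,3-silyl migration) should give (R)-3-[(tert-butyldiphenylsilyl)oxy]-2-{2,6-dimethoxy-4-[(triisopropylsilyl)oxy]phenoxy}propan-1-ol F4. Dess–Martin periodinane buffered with NaHCO3 (CH2Cl2, 0 °C) should then give the aldehyde under non-basic conditions, so the route is rejoined at 8.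

**Further compounds**
F1 | step 8 | (S)-3-[(tert-butyldiphenylsilyl)oxy]-2-{2,6-dimethoxy-4-[(triisopropylsilyl)oxy]phenoxy}-N-methoxy-N-methylpropanamide | CON(C)C(=O)[C@@H](Oc1c(OC)cc(O[Si](C(C)C)(C(C)C)C(C)C)cc1OC)CO[Si](c1ccccc1)(c1ccccc1)C(C)(C)C
F2 | step 8 | (S)-3-[(tert-butyldiphenylsilyl)oxy]-2-{2,6-dimethoxy-4-[(triisopropylsilyl)oxy]phenoxy}-1-{3-methoxy-4-[(triisopropylsilyl)oxy]phenyl}propan-1-one | COc1cc(C(=O)[C@@H](Oc2c(OC)cc(O[Si](C(C)C)(C(C)C)C(C)C)cc2OC)CO[Si](c2ccccc2)(c2ccccc2)C(C)(C)C)ccc1O[Si](C(C)C)(C(C)C)C(C)C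
F3 | step 5 | methyl (R)-3-[(tert-butyldiphenylsilyl)oxy]-2-{[(trifluoromethyl)sulfonyl]oxy}propanoate | COC(=O)[C@H](OS(=O)(=O)C(F)(F)F)CO[Si](c1ccccc1)(c1ccccc1)C(C)(C)C
F4 | step 6 | (R)-3-[(tert-butyldiphenylsilyl)oxy]-2-{2,6-dimethoxy-4-[(triisopropylsilyl)oxy]phenoxy}propan-1-ol | OC[C@@H](Oc1c(OC)cc(O[Si](C(C)C)(C(C)C)C(C)C)cc1OC)CO[Si](c1ccccc1)(c1ccccc1)C(C)(C)C
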